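**Conventions.** Neolignan numbering is used. Ring A is the 4‑oxygenated 3,5‑dimethoxyphenyl ring with its chain C7 (carbinol), C8 (aryloxy methine) and C9 (CH2OH). Ring B is the 2,6‑dimethoxyphenoxy ring (ether oxygen O4' on C4') with its chain C7', C8', C9' on C1'. In names, ArA = 4‑(benzyloxy)‑3,5‑dimethoxyphenyl and ArB‑O = 4‑{[(4S)‑2,2‑dimethyl‑1,3‑dioxolan‑4‑yl]methyl}‑2,6‑dimethoxyphenoxy.

## Analysis of the target

The target 22 is an open‑chain 8‑O‑4' neolignan: a syringylglycerol unit (ring A, C7–C9) is joined through the C8–O4' ether to a second syringyl ring (ring B) that carries a 2,3‑dihydroxypropyl chain (C7'–C9') para to the ether oxygen. It has three stereocentres. C7 (S) and C8 (R) are adjacent and erythro, meaning that the C7 hydroxyl and O4' are anti when the chain ring A–C7–C8–C9 is drawn zigzag. C8' (S) lies seven bonds from C8 and cannot be controlled from it. The C7 carbinol is benzylic and para to a phenol oxygen, so it ionises under acid (through a quinone methide once the phenol is free) and can be lost on hydrogenolysis. Both rings are electron‑rich and easily oxidised, and five hydroxyl groups must be differentiated. The skeleton is simple (no ring, one ether bond, two C–C bonds to make); the difficulty is the absolute and relative configuration of C7/C8 in an open chain. The di‑ortho‑substituted O4' makes substitution at a secondary C8 unattractive, and at the ketone oxidation level C8 is epimerisable. A wrong configuration at C8' would give a diastereomer that is hard to remove. The strategy rests on C8 being a methine bonded to C7, O4' and the C9 hydroxymethyl group. Removing H from C8 and OH from C9 reveals a 1,1‑disubstituted enol ether C8=C9 next to the C7 stereocentre, so C8 can be created last by anti‑Markovnikov hydration under control of C7.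

## Retrosynthetic reasoning

**22 back to 19.** The last three operations only remove masking groups: hydrogenolysis of the ring A benzyl ether (21), hydrolysis of the ring B acetonide (20) and desilylation at C7 (19). The order matters in the forward sense. The acid step is placed before the phenol is freed, and the hydrogenolysis is neutral and comes last.

**19 back to 17 (C8–H and C9–O).** Taking H from C8 and OH from C9 gives the enol ether 17. This cut is preferred over one at C8–O4' or C7–C8 at the sp3 level, which would need an SN2 reaction of a hindered phenoxide at a secondary carbon or an aldol reaction with weak anti control. The gain is that C8 becomes sp2, so the C8–O4' bond can be made earlier at a non‑stereogenic primary carbon. The forward reaction must place boron on C9 and deliver hydrogen to the face of C8 that makes O4' anti to the C7 oxygen.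

**17 back to 15 (C7–H).** The silyl ether 17 comes from the allylic alcohol 16, and 16 from the enone 15 by enantioselective 1,2‑reduction. C7 is the only centre of the C7/C8 pair that needs reagent control, and as a benzylic ketone it is well placed for this. The forward reaction must reduce the carbonyl without touching the enol ether.

**15 back to 11 and 12 (C8=C9).** The exocyclic methylene is cut off as the one‑carbon iminium electrophile 12. C8 of ketone 11 is the only enolisable position, so the regiochemistry is not in question.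

**11 back to 10 and 7 (C8–O4'); 10 back to 8.** The ether bond is cut at the phenacyl carbon, where displacement of bromide by a hindered phenoxide is easy. The bromo ketone 10 comes from 9, the benzyl ether of acetosyringone 8.

**7 back to 2 and 3 (C1'–C7').** C8' is taken from the chiral pool at the start. The phenol 7 comes from triol 6 and its dibenzyl precursor 5. Bond C1'–C7' is cut to the aryl Grignard reagent 4 (from bromide 2, itself from phenol 1) and the epoxide 3. The forward opening occurs at the terminal carbon and leaves the stereocentre untouched.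

## Alternatives that were turned down

**Alternative 1:** Late formation of C1'–C7'. A ring B bromide that already carries the complete, protected C7–C9 unit, the dioxane A2, would be converted into its Grignard reagent and added under copper catalysis to the epoxide 3, giving the carbinol A1.
- For: C8' comes unchanged from the chiral pool, the opening is regioselective, and the free C8' hydroxyl needs no further protection. On the reliability of this bond it equals the chosen route, which uses the same reaction in step 2.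
- Against: it disconnects the easy part. A2 must already contain the erythro C7/C8 pair, so the real stereochemical problem is only moved to an unspecified earlier stage. Magnesium insertion would have to be done on an advanced, polyoxygenated, electron‑rich bromide with a benzylic acetal oxygen, and the nucleophile, which is normally used in excess, would be the valuable fragment.
- Comparison: the chosen strategy makes this bond first, on the simple bromide 2, and spends its risk on the step that sets C8.

**Alternative 2:** C7–C8 disconnection by aryloxyallylboration. The (E)‑γ‑aryloxyallyl boronate A4 would add to the aldehyde A5 under a chiral phosphoric acid to give the homoallylic alcohol A3. Ozonolysis with reductive work‑up would then convert the vinyl group into C9–OH.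
- For: one catalytic step forms the central C–C bond and both stereocentres, and a closed chair transition state translates the (E)‑geometry into the anti relationship. On relative stereocontrol this is stronger than an open‑chain hydroboration.
- Against: A4, with a di‑ortho‑substituted aryloxy group, is not easily obtained geometrically pure, since metalation of allyl aryl ethers leads to the (Z)‑series. The electron‑rich aldehyde A5 is a slow partner, and the ozonolysis must be done in the presence of two oxidisable arenes. The step count is no lower.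
- Comparison: the chosen strategy offers a precursor made entirely by standard reactions, with C9 arriving as a carbon that needs no oxidative cleavage.

**Alternative 3:** C1–C7 disconnection by carbonyl addition. The aryltitanium reagent A8 would add to the (R)‑2‑aryloxy‑3‑silyloxypropanal A7 in the Felkin–Anh sense to give the carbinol A6.
- For: C8 is fixed beforehand with a known absolute configuration, so no catalyst‑controlled reduction is needed, and the aryl nucleophile derives from the simple bromide 2. In this respect it is stronger than the chosen route.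
- Against: A7 is an α‑aryloxy aldehyde that enolises easily, its enantioselective preparation takes several steps, and Felkin versus chelation control is again open‑chain 1,2‑induction, so it is no better in kind than the hydroboration.
- Comparison: the chosen strategy offers a shorter path through intermediates with no acidic stereocentre (17 cannot epimerise). Alternative 3 is kept as the fallback for the key step.

Key step: step 11

**Remarks on the chemistry before the steps.**
- Assumption for step 9: the coplanar ring A aryl group is taken as the larger carbonyl substituent, as in aryl alkyl ketones, so the (S)‑oxazaborolidine should give the (S)‑carbinol. If the sense proves opposite, the (R)‑catalyst is used.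
- 4‑Bromo‑2,6‑dimethoxyphenol 1 and the epoxide 3 are taken as catalogue chemicals.
- For step 11, the stereochemical model places C7–H inside, pointing toward C9. The rotamer with C7–H turned toward O4' would lead to the threo isomer.

## Steps

Step 1
Reactants: 1 4‑bromo‑2,6‑dimethoxyphenol
Product: 2 2‑(benzyloxy)‑5‑bromo‑1,3‑dimethoxybenzene
Conditions: BnBr, K2CO3, DMF, rt to 50 °C
Reagents that add atoms: benzyl bromide, BrCc1ccccc1
Why: Williamson ether synthesis; the benzyl ether masks the acidic phenol for the Grignard step and is removed later by hydrogenolysis.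

Step 2
Reactants: 2 2‑(benzyloxy)‑5‑bromo‑1,3‑dimethoxybenzene; 3 (S)‑benzyl glycidyl ether
Product: 5 (2S)‑1‑(benzyloxy)‑3‑ArA‑propan‑2‑ol, via aryl Grignard reagent 4 (not isolated)
Conditions: Mg, THF, 50 °C; then CuI (10 mol %), 3, THF, −30 to 0 °C
Reagents that add atoms: none
Why: Magnesium inserts as it does for the 3,4,5‑trimethoxyphenyl analogue, and the copper‑catalysed Grignard opening of a terminal epoxide is an SN2 attack at the unsubstituted carbon. It forms C1'–C7' and carries C8' (S) over unchanged from the chiral pool.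

Step 3
Reactants: 5 (2S)‑1‑(benzyloxy)‑3‑ArA‑propan‑2‑ol
Product: 6 (2S)‑3‑(4‑hydroxy‑3,5‑dimethoxyphenyl)propane‑1,2‑diol
Conditions: H2 (1 atm), 10% Pd/C, EtOH, rt
Reagents that add atoms: none
Why: Catalytic hydrogenolysis cleaves both the aryl benzyl and the alkyl benzyl ether; nothing else is reducible and C8' is not involved.

Step 4
Reactants: 6 (2S)‑3‑(4‑hydroxy‑3,5‑dimethoxyphenyl)propane‑1,2‑diol
Product: 7 4‑{[(4S)‑2,2‑dimethyl‑1,3‑dioxolan‑4‑yl]methyl}‑2,6‑dimethoxyphenol
Conditions: Me2C(OMe)2, pyridinium p‑toluenesulfonate (cat.), acetone, rt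
Reagents that add atoms: 2,2‑dimethoxypropane, COC(C)(C)OC
Why: Acid‑catalysed transketalisation closes the dioxolane on the terminal 1,2‑diol; the phenol forms no stable ketal and stays free for step 7.

Step 5
Reactants: 8 acetosyringone
Product: 9 1‑ArA‑ethan‑1‑one
Conditions: BnBr, K2CO3, DMF, 50 °C
Reagents that add atoms: benzyl bromide, BrCc1ccccc1
Why: Williamson ether synthesis; the benzyl ether keeps the phenol from reacting in steps 6 to 11 and leaves last under neutral conditions.

Step 6
Reactants: 9 1‑ArA‑ethan‑1‑one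
Product: 10 2‑bromo‑1‑ArA‑ethan‑1‑one
Conditions: CuBr2 (2.1 equiv), EtOAc/CHCl3, reflux
Reagents that add atoms: CuBr2, Br[Cu]Br
Why: Selective α‑monobromination of an aryl methyl ketone through its copper enolate; the acyl group deactivates ring A toward nuclear bromination.

Step 7
Reactants: 10 2‑bromo‑1‑ArA‑ethan‑1‑one; 7 4‑{[(4S)‑2,2‑dimethyl‑1,3‑dioxolan‑4‑yl]methyl}‑2,6‑dimethoxyphenol
Product: 11 1‑ArA‑2‑(ArB‑O)ethan‑1‑one
Conditions: K2CO3, acetone, rt
Reagents that add atoms: none
Why: Williamson‑type SN2 displacement of a reactive phenacyl bromide by the phenoxide of 7. This is the standard construction of the C8–O4' bond of arylglycerol aryl ethers and tolerates two ortho methoxy groups.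

Step 8
Reactants: 11 1‑ArA‑2‑(ArB‑O)ethan‑1‑one; 12 dimethylmethyleneiminium iodide
Product: 15 1‑ArA‑2‑(ArB‑O)prop‑2‑en‑1‑one, via Mannich base 13 (not isolated), via quaternary ammonium iodide 14 (not isolated)
Conditions: LiHMDS, THF, −78 °C; 12, −78 °C to rt; MeI, rt; sat. aq. NaHCO3, CH2Cl2, rt
Reagents that add atoms: none
Why: Mannich aminomethylation of the lithium enolate (C8 is the only enolisable position), exhaustive N‑methylation, then E1cB Hofmann‑type loss of trimethylamine from the acidic C8–H. The resulting 2‑aryloxy enone is a known, isolable class of captodative enone.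

Step 9
Reactants: 15 1‑ArA‑2‑(ArB‑O)prop‑2‑en‑1‑one
Product: 16 (1S)‑1‑ArA‑2‑(ArB‑O)prop‑2‑en‑1‑ol
Conditions: (S)‑Me‑CBS oxazaborolidine [(3aS)‑1‑methyl‑3,3‑diphenyltetrahydro‑1H,3H‑pyrrolo[1,2‑c][1,3,2]oxazaborole] (20 mol %), catecholborane, toluene, −78 °C; MeOH quench, aq. NaOH wash
Reagents that add atoms: none
Why: Corey–Bakshi–Shibata reduction: the catalyst binds the borane at nitrogen and the ketone at boron through the lone pair anti to the ring A aryl group, and hydride is delivered within the complex to one carbonyl face, which should set C7 as S. Catecholborane at −78 °C reduces the carbonyl 1,2 and leaves the enol ether alone.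

Step 10
Reactants: 16 (1S)‑1‑ArA‑2‑(ArB‑O)prop‑2‑en‑1‑ol
Product: 17 tert‑butyl{[(1S)‑1‑ArA‑2‑(ArB‑O)prop‑2‑en‑1‑yl]oxy}dimethylsilane
Conditions: TBSOTf, 2,6‑lutidine, CH2Cl2, −78 to 0 °C
Reagents that add atoms: tert‑butyldimethylsilyl triflate, CC(C)(C)[Si](C)(C)OS(=O)(=O)C(F)(F)F
Why: Silylation with a silyl triflate and a hindered pyridine base is fast on a hindered secondary carbinol and, being buffered, should not ionise the benzylic alcohol or open the acetonide. The bulky silyl ether also raises the steric bias for step 11.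

Step 11
Reactants: 17 tert‑butyl{[(1S)‑1‑ArA‑2‑(ArB‑O)prop‑2‑en‑1‑yl]oxy}dimethylsilane
Product: 19 (2R,3S)‑3‑ArA‑3‑[(tert‑butyldimethylsilyl)oxy]‑2‑(ArB‑O)propan‑1‑ol, via B‑alkyl‑9‑BBN adduct 18 (not isolated)
Conditions: 9‑BBN (3 equiv), THF, 0 °C to rt; then NaBO3·4H2O, THF/H2O, 0 °C to rt
Reagents that add atoms: sodium perborate tetrahydrate (NaBO3·4H2O, the peroxoborate salt), [Na+].[Na+].O[B-]1(O)OO[B-](O)(O)OO1
Why: Substrate‑directed Brown hydroboration–oxidation: the B–H bond of 9‑borabicyclo[3.3.1]nonane adds syn across C8=C9 through a four‑centre transition state, boron going to the terminal C9 for steric reasons and because the ether oxygen stabilises positive charge developing at C8. No ring is closed; the only new stereocentre is C8, and it is controlled by C7 through 1,2‑induction. In the staggered transition state the C7–H bond takes the inside position facing C9, where the bulky borane arrives, the silyloxy group lies outside near O4', and the ring A aryl group stands anti to the forming C8–H bond, so hydrogen enters the face of C8 opposite ring A. This should place O4' anti to the C7 oxygen along ring A–C7–C8–C9, which is the (8R) erythro isomer; the rotamer with C7–H turned toward O4' would give the threo isomer and is disfavoured because it pushes aryl or silyloxy into the inside position against the borane. The closest known reactions are the anti‑selective 9‑BBN hydroboration of 2‑methylallyl alcohol derivatives with a carbinol stereocentre and the hydroboration of ketone‑derived enol ethers with boron at the β‑carbon; this step combines the two. The step needs regioselectivity (secured by the enol ether), 1,2‑anti diastereoselectivity (bulk of 9‑BBN, the silyl ether, and the C–O bond avoiding the anti position) and chemoselectivity against β‑elimination of the ring B phenoxide from 18. For the last point a weakly Lewis‑acidic B‑alkyl‑9‑BBN and a mild, nearly neutral perborate oxidation are used and the mixture is never heated. The oxidation moves C9 from boron to oxygen and does not touch C8.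

Step 12
Reactants: 19 (2R,3S)‑3‑ArA‑3‑[(tert‑butyldimethylsilyl)oxy]‑2‑(ArB‑O)propan‑1‑ol
Product: 20 (1S,2R)‑1‑ArA‑2‑(ArB‑O)propane‑1,3‑diol
Conditions: Bu4NF, THF, 0 °C to rt
Reagents that add atoms: none
Why: Fluoride‑mediated desilylation driven by the Si–F bond; acetonide, benzyl ether and both stereocentres are not affected, and any 1,3‑silyl shift in 19 is harmless because the same diol results.

Step 13
Reactants: 20 (1S,2R)‑1‑ArA‑2‑(ArB‑O)propane‑1,3‑diol
Product: 21 (1S,2R)‑1‑ArA‑2‑{4‑[(2S)‑2,3‑dihydroxypropyl]‑2,6‑dimethoxyphenoxy}propane‑1,3‑diol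
Conditions: AcOH/H2O (4:1), rt to 40 °C
Reagents that add atoms: none
Why: Acid‑catalysed acetal hydrolysis of the terminal dioxolane. It is run while the ring A phenol is still benzylated, so that C7 cannot ionise through a quinone methide, and in a non‑alcoholic medium, so that no benzylic ether can form.

Step 14
Reactants: 21 (1S,2R)‑1‑ArA‑2‑{4‑[(2S)‑2,3‑dihydroxypropyl]‑2,6‑dimethoxyphenoxy}propane‑1,3‑diol
Product: 22 (1S,2R)‑2‑{4‑[(2S)‑2,3‑dihydroxypropyl]‑2,6‑dimethoxyphenoxy}‑1‑(4‑hydroxy‑3,5‑dimethoxyphenyl)propane‑1,3‑diol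
Conditions: H2 (1 atm), 10% Pd/C, EtOAc/EtOH, rt
Reagents that add atoms: none
Why: Hydrogenolysis of an aryl benzyl ether under neutral conditions at one atmosphere is much faster than cleavage of the secondary benzylic C7–O bond; the reaction is stopped after uptake of one equivalent.

## Compound list

1 | 4‑bromo‑2,6‑dimethoxyphenol | COc1cc(Br)cc(OC)c1O | starting material
2 | 2‑(benzyloxy)‑5‑bromo‑1,3‑dimethoxybenzene | COc1cc(Br)cc(OC)c1OCc1ccccc1 | intermediate
3 | (S)‑benzyl glycidyl ether, (2S)‑2‑[(benzyloxy)methyl]oxirane | C1[C@H](O1)COCc1ccccc1 | starting material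
4 | [4‑(benzyloxy)‑3,5‑dimethoxyphenyl]magnesium bromide | COc1cc([Mg]Br)cc(OC)c1OCc1ccccc1 | intermediate (not isolated)
5 | (2S)‑1‑(benzyloxy)‑3‑[4‑(benzyloxy)‑3,5‑dimethoxyphenyl]propan‑2‑ol | COc1cc(C[C@H](O)COCc2ccccc2)cc(OC)c1OCc1ccccc1 | intermediate
6 | (2S)‑3‑(4‑hydroxy‑3,5‑dimethoxyphenyl)propane‑1,2‑diol | COc1cc(C[C@H](O)CO)cc(OC)c1O | intermediate
7 | 4‑{[(4S)‑2,2‑dimethyl‑1,3‑dioxolan‑4‑yl]methyl}‑2,6‑dimethoxyphenol | COc1cc(C[C@H]2COC(C)(C)O2)cc(OC)c1O | intermediate
8 | acetosyringone | CC(=O)c1cc(OC)c(O)c(OC)c1 | starting material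
9 | 1‑[4‑(benzyloxy)‑3,5‑dimethoxyphenyl]ethan‑1‑one | CC(=O)c1cc(OC)c(OCc2ccccc2)c(OC)c1 | intermediate
10 | 2‑bromo‑1‑[4‑(benzyloxy)‑3,5‑dimethoxyphenyl]ethan‑1‑one | BrCC(=O)c1cc(OC)c(OCc2ccccc2)c(OC)c1 | intermediate
11 | 1‑ArA‑2‑(ArB‑O)ethan‑1‑one | COc1cc(C(=O)COc2c(OC)cc(C[C@H]3COC(C)(C)O3)cc2OC)cc(OC)c1OCc1ccccc1 | intermediate
12 | dimethylmethyleneiminium iodide | C[N+](C)=C.[I-] | starting material
13 | 1‑ArA‑3‑(dimethylamino)‑2‑(ArB‑O)propan‑1‑one (both C8 epimers) | COc1cc(C(=O)C(CN(C)C)Oc2c(OC)cc(C[C@H]3COC(C)(C)O3)cc2OC)cc(OC)c1OCc1ccccc1 | intermediate (not isolated)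
14 | 3‑ArA‑N,N,N‑trimethyl‑3‑oxo‑2‑(ArB‑O)propan‑1‑aminium iodide (both C8 epimers) | COc1cc(C(=O)C(C[N+](C)(C)C)Oc2c(OC)cc(C[C@H]3COC(C)(C)O3)cc2OC)cc(OC)c1OCc1ccccc1.[I-] | intermediate (not isolated)
15 | 1‑ArA‑2‑(ArB‑O)prop‑2‑en‑1‑one | COc1cc(C(=O)C(=C)Oc2c(OC)cc(C[C@H]3COC(C)(C)O3)cc2OC)cc(OC)c1OCc1ccccc1 | intermediate
16 | (1S)‑1‑ArA‑2‑(ArB‑O)prop‑2‑en‑1‑ol | COc1cc([C@H](O)C(=C)Oc2c(OC)cc(C[C@H]3COC(C)(C)O3)cc2OC)cc(OC)c1OCc1ccccc1 | intermediate
17 | tert‑butyl{[(1S)‑1‑ArA‑2‑(ArB‑O)prop‑2‑en‑1‑yl]oxy}dimethylsilane (precursor of the key step) | COc1cc([C@H](O[Si](C)(C)C(C)(C)C)C(=C)Oc2c(OC)cc(C[C@H]3COC(C)(C)O3)cc2OC)cc(OC)c1OCc1ccccc1 | intermediate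
18 | 9‑[(2R,3S)‑3‑ArA‑3‑[(tert‑butyldimethylsilyl)oxy]‑2‑(ArB‑O)propyl]‑9‑borabicyclo[3.3.1]nonane | COc1cc([C@H](O[Si](C)(C)C(C)(C)C)[C@@H](CB2C3CCCC2CCC3)Oc2c(OC)cc(C[C@H]3COC(C)(C)O3)cc2OC)cc(OC)c1OCc1ccccc1 | intermediate (not isolated)
19 | (2R,3S)‑3‑ArA‑3‑[(tert‑butyldimethylsilyl)oxy]‑2‑(ArB‑O)propan‑1‑ol (product of the key step) | COc1cc([C@H](O[Si](C)(C)C(C)(C)C)[C@@H](CO)Oc2c(OC)cc(C[C@H]3COC(C)(C)O3)cc2OC)cc(OC)c1OCc1ccccc1 | intermediate
20 | (1S,2R)‑1‑ArA‑2‑(ArB‑O)propane‑1,3‑diol | COc1cc([C@H](O)[C@@H](CO)Oc2c(OC)cc(C[C@H]3COC(C)(C)O3)cc2OC)cc(OC)c1OCc1ccccc1 | intermediate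
21 | (1S,2R)‑1‑ArA‑2‑{4‑[(2S)‑2,3‑dihydroxypropyl]‑2,6‑dimethoxyphenoxy}propane‑1,3‑diol | COc1cc([C@H](O)[C@@H](CO)Oc2c(OC)cc(C[C@H](O)CO)cc2OC)cc(OC)c1OCc1ccccc1 | intermediate
22 | (1S,2R)‑2‑{4‑[(2S)‑2,3‑dihydroxypropyl]‑2,6‑dimethoxyphenoxy}‑1‑(4‑hydroxy‑3,5‑dimethoxyphenyl)propane‑1,3‑diol | COc1cc([C@H](O)[C@@H](CO)Oc2c(OC)cc(C[C@H](O)CO)cc2OC)cc(OC)c1O | target

## Step count and least certain steps

Total: 14 steps. Longest linear sequence: 12 steps (1, 2, 3, 4, 7, 8, 9, 10, 11, 12, 13, 14, from phenol 1). The ring A branch (steps 5 and 6) joins at step 7.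

**Step 11 (key step).** Two things may go wrong. First, facial discrimination may be poor: the choice between ring A aryl and silyloxy for the anti position is open‑chain and has not been calibrated for a 2‑aryloxy substituent, so erythro/threo mixtures are possible. Second, the β‑aryloxyalkylborane 18 may lose the ring B phenoxide by β‑elimination, especially if the hindered alkene forces long reaction times.
Fallback (sets out from phenol 7 and the Grignard reagent 4, rejoins at 20): C8 is taken from the chiral pool and C7 is made last.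
- Commercial (S)‑3‑(benzyloxy)propane‑1,2‑diol F1 is silylated at the primary hydroxyl (TBSCl, imidazole) to (R)‑1‑(benzyloxy)‑3‑[(tert‑butyldimethylsilyl)oxy]propan‑2‑ol F2.
- A Mitsunobu reaction with 7 (PPh3, diisopropyl azodicarboxylate) inverts the carbinol and gives the (S)‑aryl ether F3.
- Hydrogenolysis gives the (S)‑primary alcohol F4, and Dess–Martin oxidation gives the (R)‑aldehyde F5, which is used cold and at once.
- Reagent 4 is transmetalated with ClTi(OiPr)3 to the aryltitanium reagent F6, which should add to F5 in the Felkin–Anh sense to give the (1S,2R)‑carbinol F7.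
- Fluoride then gives 20.

**Step 9.** Enantioface discrimination may be poor or even reversed, because both carbonyl substituents are sp2 groups of similar size. Partial conjugate reduction by the borane is a second risk.
Fallback (sets out from 15, rejoins at 16): Luche reduction (NaBH4, CeCl3·7H2O, MeOH) gives the C7‑epimeric alcohol F8. Esterification with (S)‑O‑methylmandelic acid (dicyclohexylcarbodiimide, 4‑dimethylaminopyridine) gives the diastereomeric esters, the (7S)‑ester F9 and the (7R)‑ester F10, which are separated by chromatography. Methanolysis of F9 (K2CO3, MeOH) gives 16. F10 is recycled by methanolysis and MnO2 oxidation back to 15.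

**Step 8.** Over‑reaction in the Mannich stage (double aminomethylation) or addition of amine to the electrophilic enone during the elimination would lower the throughput.
Fallback (sets out from 11, rejoins at 15): aldol hydroxymethylation with aqueous formaldehyde and K2CO3 gives the β‑hydroxy ketone F11. MsCl and Et3N convert it through the mesylate F12, which is not isolated, by E1cB elimination into 15.

**Step 14.** Over‑reduction is possible: the free, electron‑rich benzylic C7–O bond may be cleaved by hydrogenolysis along with the benzyl ether.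
Fallback (sets out from 19, rejoins at 22): the order of the end game is changed so that the benzyl group is removed while C7 is still silylated. Hydrogenolysis of 19 gives the phenol F13, fluoride gives the triol acetonide F14, and brief treatment with aqueous acetic acid at room temperature gives 22.

## Further compounds

F1 | step 11 | (S)‑3‑(benzyloxy)propane‑1,2‑diol | OC[C@H](O)COCc1ccccc1
F2 | step 11 | (R)‑1‑(benzyloxy)‑3‑[(tert‑butyldimethylsilyl)oxy]propan‑2‑ol | CC(C)(C)[Si](C)(C)OC[C@H](O)COCc1ccccc1
F3 | step 11 | {[(2S)‑3‑(benzyloxy)‑2‑(ArB‑O)propyl]oxy}(tert‑butyl)dimethylsilane | CC(C)(C)[Si](C)(C)OC[C@@H](Oc1c(OC)cc(C[C@H]2COC(C)(C)O2)cc1OC)COCc1ccccc1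
F4 | step 11 | (2S)‑3‑[(tert‑butyldimethylsilyl)oxy]‑2‑(ArB‑O)propan‑1‑ol | CC(C)(C)[Si](C)(C)OC[C@@H](Oc1c(OC)cc(C[C@H]2COC(C)(C)O2)cc1OC)CO
F5 | step 11 | (2R)‑3‑[(tert‑butyldimethylsilyl)oxy]‑2‑(ArB‑O)propanal | CC(C)(C)[Si](C)(C)OC[C@@H](Oc1c(OC)cc(C[C@H]2COC(C)(C)O2)cc1OC)C=O
F6 | step 11 | [4‑(benzyloxy)‑3,5‑dimethoxyphenyl]titanium triisopropoxide | COc1cc([Ti](OC(C)C)(OC(C)C)OC(C)C)cc(OC)c1OCc1ccccc1
F7 | step 11 | (1S,2R)‑1‑ArA‑3‑[(tert‑butyldimethylsilyl)oxy]‑2‑(ArB‑O)propan‑1‑ol | COc1cc([C@H](O)[C@@H](CO[Si](C)(C)C(C)(C)C)Oc2c(OC)cc(C[C@H]3COC(C)(C)O3)cc2OC)cc(OC)c1OCc1ccccc1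
F8 | step 9 | 1‑ArA‑2‑(ArB‑O)prop‑2‑en‑1‑ol, both C7 epimers | COc1cc(C(O)C(=C)Oc2c(OC)cc(C[C@H]3COC(C)(C)O3)cc2OC)cc(OC)c1OCc1ccccc1
F9 | step 9 | (1S)‑1‑ArA‑2‑(ArB‑O)prop‑2‑en‑1‑yl (2S)‑2‑methoxy‑2‑phenylacetate | COc1cc([C@H](OC(=O)[C@@H](OC)c2ccccc2)C(=C)Oc2c(OC)cc(C[C@H]3COC(C)(C)O3)cc2OC)cc(OC)c1OCc1ccccc1
F10 | step 9 | (1R)‑1‑ArA‑2‑(ArB‑O)prop‑2‑en‑1‑yl (2S)‑2‑methoxy‑2‑phenylacetate | COc1cc([C@@H](OC(=O)[C@@H](OC)c2ccccc2)C(=C)Oc2c(OC)cc(C[C@H]3COC(C)(C)O3)cc2OC)cc(OC)c1OCc1ccccc1
F11 | step 8 | 1‑ArA‑3‑hydroxy‑2‑(ArB‑O)propan‑1‑one, both C8 epimers | COc1cc(C(=O)C(CO)Oc2c(OC)cc(C[C@H]3COC(C)(C)O3)cc2OC)cc(OC)c1OCc1ccccc1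
F12 | step 8 | 3‑ArA‑3‑oxo‑2‑(ArB‑O)propyl methanesulfonate, both C8 epimers | COc1cc(C(=O)C(COS(C)(=O)=O)Oc2c(OC)cc(C[C@H]3COC(C)(C)O3)cc2OC)cc(OC)c1OCc1ccccc1
F13 | step 14 | 4‑[(1S,2R)‑1‑[(tert‑butyldimethylsilyl)oxy]‑3‑hydroxy‑2‑(ArB‑O)propyl]‑2,6‑dimethoxyphenol | COc1cc([C@H](O[Si](C)(C)C(C)(C)C)[C@@H](CO)Oc2c(OC)cc(C[C@H]3COC(C)(C)O3)cc2OC)cc(OC)c1O
F14 | step 14 | (1S,2R)‑1‑(4‑hydroxy‑3,5‑dimethoxyphenyl)‑2‑(ArB‑O)propane‑1,3‑diol | COc1cc([C@H](O)[C@@H](CO)Oc2c(OC)cc(C[C@H]3COC(C)(C)O3)cc2OC)cc(OC)c1O
A1 | alternative 1 | (2S)‑1‑(benzyloxy)‑3‑{4‑[(4S,5R)‑4‑ArA‑2,2‑dimethyl‑1,3‑dioxan‑5‑yloxy]‑3,5‑dimethoxyphenyl}propan‑2‑ol | COc1cc([C@@H]3OC(C)(C)OC[C@H]3Oc2c(OC)cc(C[C@H](O)COCc4ccccc4)cc2OC)cc(OC)c1OCc1ccccc1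
A2 | alternative 1 | (4S,5R)‑4‑ArA‑5‑(4‑bromo‑2,6‑dimethoxyphenoxy)‑2,2‑dimethyl‑1,3‑dioxane | COc1cc([C@@H]3OC(C)(C)OC[C@H]3Oc2c(OC)cc(Br)cc2OC)cc(OC)c1OCc1ccccc1
A3 | alternative 2 | (1S,2R)‑1‑ArA‑2‑(ArB‑O)but‑3‑en‑1‑ol | COc1cc([C@H](O)[C@@H](C=C)Oc2c(OC)cc(C[C@H]3COC(C)(C)O3)cc2OC)cc(OC)c1OCc1ccccc1
A4 | alternative 2 | 2‑[(2E)‑3‑(ArB‑O)prop‑2‑en‑1‑yl]‑4,4,5,5‑tetramethyl‑1,3,2‑dioxaborolane | COc1cc(C[C@H]2COC(C)(C)O2)cc(OC)c1O/C=C/CB1OC(C)(C)C(C)(C)O1
A5 | alternative 2 | 4‑(benzyloxy)‑3,5‑dimethoxybenzaldehyde | COc1cc(C=O)cc(OC)c1OCc1ccccc1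
A6 | alternative 3 | (1S,2R)‑1‑ArA‑3‑[(tert‑butyldimethylsilyl)oxy]‑2‑(ArB‑O)propan‑1‑ol | COc1cc([C@H](O)[C@@H](CO[Si](C)(C)C(C)(C)C)Oc2c(OC)cc(C[C@H]3COC(C)(C)O3)cc2OC)cc(OC)c1OCc1ccccc1
A7 | alternative 3 | (2R)‑3‑[(tert‑butyldimethylsilyl)oxy]‑2‑(ArB‑O)propanal | O=C[C@@H](CO[Si](C)(C)C(C)(C)C)Oc1c(OC)cc(C[C@H]2COC(C)(C)O2)cc1OC
A8 | alternative 3 | [4‑(benzyloxy)‑3,5‑dimethoxyphenyl]titanium triisopropoxide | COc1cc([Ti](OC(C)C)(OC(C)C)OC(C)C)cc(OC)c1OCc1ccccc1
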